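The isoflavanone is cut at the C2–C3 bond of ring C. The feature used is that C2 is a methylene held between O1 (the oxygen on ring A) and the only stereocentre, C3. C2 can therefore travel through the synthesis as the methyl carbon of a ring A methyl ether. A chiral dirhodium carboxylate converts a diaryl α-diazoketone into a carbenoid at C3, which inserts into a C–H bond of this methoxy group. That one operation forms C2–C3, closes ring C and fixes the (3S) configuration. The precursor is open-chain: silylated ring A with its ortho methoxy group sits on the carbonyl carbon, and the geranylated, silylated ring B sits on the diazo carbon.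

Key step: step 9

Structure check: the stereocentre in the target SMILES reads (3S) (C4 > C2 > C1' > H), and the side chain is the E (geranyl) isomer.

Assumption: the sense of induction of Rh2(PTAD)4 in this 1,6 insertion cannot be read safely from related cyclisations. Its two enantiomers are equally available, and the catalyst is defined as the one that gives 16, as judged by an ECD check of the final product against the calculated (3S) curve.

Design points:
- **Protecting groups:** only silyl ethers are near the carbenoid. An acetal or benzyl ether on O-2' or O-5 would offer a more activated C–H bond, and a free OH would undergo O–H insertion. The MOM group needed for the lithiations is therefore exchanged before the coupling.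
- **Iodination:** iodine is introduced through an aryllithium. Electrophilic iodination would attack the alkenes and would not be regioselective.
- **Diazomethyl ketone:** it is made from a methyl ketone, which avoids an acid chloride and diazomethane.

Step 1
Reactants: 1 3-methoxyphenol
Product: 2 1-methoxy-3-(methoxymethoxy)benzene
Conditions: MOMCl, iPr2NEt, CH2Cl2, 0 °C → 23 °C
Reagents that add atoms: chloromethyl methyl ether, COCCl
Why: Williamson-type O-alkylation of the phenol installs the acetal ether that is the stronger of the two directing groups in both lithiations that follow.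

Step 2
Reactants: 2 1-methoxy-3-(methoxymethoxy)benzene; 3 geranyl bromide [(2E)-1-bromo-3,7-dimethylocta-2,6-diene]
Product: 5 2-[(2E)-3,7-dimethylocta-2,6-dienyl]-1-methoxy-3-(methoxymethoxy)benzene, via aryllithium 4 (not isolated)
Conditions: n-BuLi, THF, 0 °C → 23 °C, 1 h; CuBr·SMe2 (10 mol %), 3, −78 °C → 0 °C
Reagents that add atoms: n-butyllithium, [Li]CCCC (its lithium is found in intermediate 4 only)
Why: Directed ortho-metalation takes the C–H flanked by both oxygen substituents because it is the most acidic and doubly coordinated site, and the copper-catalysed SN2 allylation of the aryllithium by the primary allylic bromide keeps the linear chain and the E alkene.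

Step 3
Reactants: 5 2-[(2E)-3,7-dimethylocta-2,6-dienyl]-1-methoxy-3-(methoxymethoxy)benzene
Product: 7 2-[(2E)-3,7-dimethylocta-2,6-dienyl]-4-iodo-1-methoxy-3-(methoxymethoxy)benzene, via aryllithium 6 (not isolated)
Conditions: s-BuLi, TMEDA, THF, −78 °C, 1 h; I2 in THF, −78 °C → 0 °C; aq. Na2S2O3
Reagents that add atoms: iodine, [I][I]; sec-butyllithium, [Li]C(C)CC (its lithium is found in intermediate 6 only)
Why: A second directed ortho-metalation goes ortho to OMOM, a better directing group than OMe, while the benzylic-allylic CH2 is twisted out of conjugation by its two ortho neighbours and is not competitive for an alkyllithium at −78 °C, and iodinolysis of the aryllithium is much faster than addition of iodine to the trisubstituted alkenes.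

Step 4
Reactants: 7 2-[(2E)-3,7-dimethylocta-2,6-dienyl]-4-iodo-1-methoxy-3-(methoxymethoxy)benzene
Product: 8 2-[(2E)-3,7-dimethylocta-2,6-dienyl]-6-iodo-3-methoxyphenol
Conditions: p-TsOH·H2O (10 mol %), MeOH, 40 °C
Reagents that add atoms: none
Why: Acid-catalysed transacetalisation to methanol removes the MOM group, which must go because its OCH2O hydrogens would sit in a 1,5 relation to the later carbenoid, and catalytic acid in a nucleophilic solvent at mild temperature is too weak to add the phenol to the C2''=C3'' alkene of the geranyl chain.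

Step 5
Reactants: 8 2-[(2E)-3,7-dimethylocta-2,6-dienyl]-6-iodo-3-methoxyphenol
Product: 9 tert-butyl{2-[(2E)-3,7-dimethylocta-2,6-dienyl]-6-iodo-3-methoxyphenoxy}dimethylsilane
Conditions: TBSCl, imidazole, DMF, 23 → 40 °C
Reagents that add atoms: tert-butyldimethylsilyl chloride, CC(C)(C)[Si](C)(C)Cl
Why: Imidazole-promoted silylation of the phenol gives an ether whose oxygen is neither nucleophilic nor flanked by activated C–H bonds and which falls to fluoride at the end.

Step 6
Reactants: 10 1-(2,4-dihydroxy-6-methoxyphenyl)ethanone (2',4'-dihydroxy-6'-methoxyacetophenone, a catalogue compound)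
Product: 11 1-[2-methoxy-4,6-bis(tert-butyldimethylsilyloxy)phenyl]ethanone
Conditions: TBSCl (3 equiv), imidazole, DMAP (10 mol %), DMF, 40 °C
Reagents that add atoms: tert-butyldimethylsilyl chloride, CC(C)(C)[Si](C)(C)Cl
Why: Exhaustive imidazole/DMAP-promoted silylation covers the free 4-OH at once and, with excess reagent and gentle warming, the hydrogen-bonded 2-OH as in simple 2-hydroxyacetophenones, so that no O–H bond is left for the carbenoid.

Step 7
Reactants: 11 1-[2-methoxy-4,6-bis(tert-butyldimethylsilyloxy)phenyl]ethanone
Product: 14 2-diazo-1-[2-methoxy-4,6-bis(tert-butyldimethylsilyloxy)phenyl]ethanone, via lithium enolate 12 (not isolated), via trifluoroacetyl ketone 13 (not isolated)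
Conditions: LiHMDS, THF, −78 °C, 20 min; CF3CO2CH2CF3, −78 °C, 10 min; cold 5% aq. HCl wash, concentrate; p-ABSA, Et3N, MeCN, 23 °C
Reagents that add atoms: 4-acetamidobenzenesulfonyl azide, CC(=O)Nc1ccc(cc1)S(=O)(=O)N=[N+]=[N-]; 2,2,2-trifluoroethyl trifluoroacetate, O=C(OCC(F)(F)F)C(F)(F)F (its CF3CO group is found in intermediate 13 only); lithium hexamethyldisilazide, [Li]N([Si](C)(C)C)[Si](C)(C)C (its lithium is found in intermediate 12 only)
Why: Detrifluoroacetylative diazo transfer (a Regitz-type diazo transfer to an activated methyl ketone): the kinetic enolate is C-acylated within minutes at −78 °C, before any O-to-O silyl shift, and the 1,3-diketone takes up N2 from the sulfonyl azide and sheds the trifluoroacetyl group onto the sulfonamide nitrogen.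

Step 8
Reactants: 14 2-diazo-1-[2-methoxy-4,6-bis(tert-butyldimethylsilyloxy)phenyl]ethanone; 9 tert-butyl{2-[(2E)-3,7-dimethylocta-2,6-dienyl]-6-iodo-3-methoxyphenoxy}dimethylsilane
Product: 15 2-diazo-1-[2-methoxy-4,6-bis(tert-butyldimethylsilyloxy)phenyl]-2-{2-(tert-butyldimethylsilyloxy)-3-[(2E)-3,7-dimethylocta-2,6-dienyl]-4-methoxyphenyl}ethanone
Conditions: Pd(PPh3)4 (5 mol %), Ag2CO3 (0.5 equiv), Et3N (1.3 equiv), toluene, 23 °C, dark
Reagents that add atoms: none
Why: Palladium-catalysed C–H arylation of an acyldiazomethane with an aryl iodide proceeds by oxidative addition to zerovalent palladium, silver-assisted iodide abstraction with deprotonation of the diazo C–H, and reductive elimination from the aryl(diazoalkyl)palladium species, all at room temperature where the diazo group is retained and silyl ethers and trisubstituted alkenes are inert.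

Step 9
Reactants: 15 2-diazo-1-[2-methoxy-4,6-bis(tert-butyldimethylsilyloxy)phenyl]-2-{2-(tert-butyldimethylsilyloxy)-3-[(2E)-3,7-dimethylocta-2,6-dienyl]-4-methoxyphenyl}ethanone
Product: 16 (3S)-5,7-bis(tert-butyldimethylsilyloxy)-3-{2-(tert-butyldimethylsilyloxy)-3-[(2E)-3,7-dimethylocta-2,6-dienyl]-4-methoxyphenyl}chroman-4-one
Conditions: Rh2(PTAD)4 {dirhodium tetrakis[(1-adamantyl)(phthalimido)acetate]} (1 mol %, the enantiomer that delivers 3S), CH2Cl2, 4 Å MS, slow addition of 15 over 2 h (final 0.01 M), 0 °C → 23 °C
Reagents that add atoms: none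
Why: The diazo carbon attacks an axial site of the divalent-rhodium dimer, N2 leaves, and the donor/acceptor carbenoid at C3 takes up a C–H bond of the neighbouring ArO–CH3 through a concerted, asynchronous three-centre transition state that makes C2–C3 and C3–H together and frees the catalyst. The closest known reaction types are the dirhodium-carboxylate-catalysed cyclisation of 2-alkoxyaryl α-diazoketones to chroman-4-ones and the insertion of aryl-substituted carbenoids into methyl ether C–H bonds. Ring C closes by 1,6 C–H insertion (cyclic array C3–C4–C4a–C8a–O1–C2), and a 1,5 insertion is excluded because the fifth atom of the chain is the oxygen itself. C3 is set by the chiral pocket of the four phthalimido-carboxylate ligands, which leaves one face of the carbenoid open to the C–H bond, and since hydrogen arrives in the same event no enol is passed and the carbenoid carries no β-hydrogen that could shift. Insertion has to beat attack of O1 on the carbenoid (oxonium ylide, then methyl 1,2-shift to a 2-methylcoumaranone), migration of ring A (Wolff type) and reaction at the alkenes; in its favour, methyl migrates poorly from a reversibly formed ylide and the aryl donor tempers the carbenoid. In addition, silicon leaves O-5 and O-2' poorly nucleophilic and without activated C–H bonds, the meta-placed geranyl chain cannot fold back, and slow addition at high dilution keeps the alkenes of a second molecule away.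

Step 10
Reactants: 16 (3S)-5,7-bis(tert-butyldimethylsilyloxy)-3-{2-(tert-butyldimethylsilyloxy)-3-[(2E)-3,7-dimethylocta-2,6-dienyl]-4-methoxyphenyl}chroman-4-one
Product: 17 (3S)-5,7-dihydroxy-3-{3-[(2E)-3,7-dimethylocta-2,6-dienyl]-2-hydroxy-4-methoxyphenyl}chroman-4-one (CNP0303304.1)
Conditions: HF·pyridine, pyridine, THF, 0 °C → 23 °C (polypropylene vessel); pH 6–7 phosphate buffer work-up
Reagents that add atoms: none
Why: Fluoride-driven Si–O cleavage in an acidic pyridine buffer frees the three phenols without generating phenoxide or enolate, so C3 is not epimerised, and the medium is too weakly acidic to cyclise the 2'-OH onto the geranyl alkene or onto C4.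

Compound list
1 | 3-methoxyphenol | COc1cccc(O)c1 | starting material
2 | 1-methoxy-3-(methoxymethoxy)benzene | COCOc1cccc(OC)c1 | intermediate
3 | geranyl bromide, (2E)-1-bromo-3,7-dimethylocta-2,6-diene | BrC/C=C(\C)CCC=C(C)C | starting material
4 | [2-methoxy-6-(methoxymethoxy)phenyl]lithium | [Li]c1c(OC)cccc1OCOC | intermediate
5 | 2-[(2E)-3,7-dimethylocta-2,6-dienyl]-1-methoxy-3-(methoxymethoxy)benzene | COCOc1cccc(OC)c1C/C=C(\C)CCC=C(C)C | intermediate
6 | {3-[(2E)-3,7-dimethylocta-2,6-dienyl]-4-methoxy-2-(methoxymethoxy)phenyl}lithium | [Li]c1ccc(OC)c(C/C=C(\C)CCC=C(C)C)c1OCOC | intermediate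
7 | 2-[(2E)-3,7-dimethylocta-2,6-dienyl]-4-iodo-1-methoxy-3-(methoxymethoxy)benzene | COCOc1c(I)ccc(OC)c1C/C=C(\C)CCC=C(C)C | intermediate
8 | 2-[(2E)-3,7-dimethylocta-2,6-dienyl]-6-iodo-3-methoxyphenol | COc1ccc(I)c(O)c1C/C=C(\C)CCC=C(C)C | intermediate
9 | tert-butyl{2-[(2E)-3,7-dimethylocta-2,6-dienyl]-6-iodo-3-methoxyphenoxy}dimethylsilane | COc1ccc(I)c(O[Si](C)(C)C(C)(C)C)c1C/C=C(\C)CCC=C(C)C | intermediate
10 | 1-(2,4-dihydroxy-6-methoxyphenyl)ethanone | COc1cc(O)cc(O)c1C(C)=O | starting material
11 | 1-[2-methoxy-4,6-bis(tert-butyldimethylsilyloxy)phenyl]ethanone | COc1cc(O[Si](C)(C)C(C)(C)C)cc(O[Si](C)(C)C(C)(C)C)c1C(C)=O | intermediate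
12 | lithium enolate of 11 | COc1cc(O[Si](C)(C)C(C)(C)C)cc(O[Si](C)(C)C(C)(C)C)c1C(=C)O[Li] | intermediate
13 | 4,4,4-trifluoro-1-[2-methoxy-4,6-bis(tert-butyldimethylsilyloxy)phenyl]butane-1,3-dione | COc1cc(O[Si](C)(C)C(C)(C)C)cc(O[Si](C)(C)C(C)(C)C)c1C(=O)CC(=O)C(F)(F)F | intermediate
14 | 2-diazo-1-[2-methoxy-4,6-bis(tert-butyldimethylsilyloxy)phenyl]ethanone | COc1cc(O[Si](C)(C)C(C)(C)C)cc(O[Si](C)(C)C(C)(C)C)c1C(=O)C=[N+]=[N-] | intermediate
15 | 2-diazo-1-[2-methoxy-4,6-bis(tert-butyldimethylsilyloxy)phenyl]-2-{2-(tert-butyldimethylsilyloxy)-3-[(2E)-3,7-dimethylocta-2,6-dienyl]-4-methoxyphenyl}ethanone | COc1cc(O[Si](C)(C)C(C)(C)C)cc(O[Si](C)(C)C(C)(C)C)c1C(=O)C(=[N+]=[N-])c1ccc(OC)c(C/C=C(\C)CCC=C(C)C)c1O[Si](C)(C)C(C)(C)C | intermediate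
16 | (3S)-5,7-bis(tert-butyldimethylsilyloxy)-3-{2-(tert-butyldimethylsilyloxy)-3-[(2E)-3,7-dimethylocta-2,6-dienyl]-4-methoxyphenyl}chroman-4-one | COc1ccc([C@H]2COc3cc(O[Si](C)(C)C(C)(C)C)cc(O[Si](C)(C)C(C)(C)C)c3C2=O)c(O[Si](C)(C)C(C)(C)C)c1C/C=C(\C)CCC=C(C)C | intermediate
17 | (3S)-5,7-dihydroxy-3-{3-[(2E)-3,7-dimethylocta-2,6-dienyl]-2-hydroxy-4-methoxyphenyl}chroman-4-one | COc1ccc([C@H]2COc3cc(O)cc(O)c3C2=O)c(O)c1C/C=C(\C)CCC=C(C)C | target

Total step count: 10. Longest linear sequence: 8 (steps 1–5, then 8–10). Steps 6 and 7 form the short second branch.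

Steps most likely to fail

Step 9. Several things may go wrong:
- capture of the carbenoid by the lone pair of the methoxy oxygen, followed by methyl migration;
- migration of ring A to the carbenoid carbon;
- sluggish loss of dinitrogen at the crowded diazo carbon;
- weak facial discrimination.

The fallback gives up the insertion: ring C is taken ready-made and C3 is set by dynamic kinetic resolution. It sets out from iodide 9 and comes back to the route at 16. Commercial 5,7-dihydroxychroman-4-one is silylated (TBSCl, imidazole, DMF) to 5,7-bis(tert-butyldimethylsilyloxy)chroman-4-one F1. Palladium-catalysed ketone α-arylation of this with 9 (Pd2(dba)3, P(t-Bu)3·HBF4, K3PO4, toluene, 80 °C) should give the racemic tris-silyl isoflavanone F2. Noyori–Ikariya transfer hydrogenation under racemising conditions (RuCl(p-cymene)[(S,S)-TsDPEN], HCO2H/Et3N, EtOAc, 40 °C) should then funnel both enantiomers through the labile C3 into the cis-(3S,4S)-isoflavan-4-ol F3. Dess–Martin oxidation (NaHCO3-buffered, CH2Cl2, 0 °C) returns 16 without touching C3.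

Step 8. What may go wrong is slow oxidative addition and slow C–C bond formation between two ortho-crowded partners, or palladium-induced loss of dinitrogen from the product. The fallback makes the C–C bond first and introduces the diazo group afterwards. It sets out from ketone 11 and iodide 9 and comes back to the route at 15. Enolate α-arylation (Pd2(dba)3, XPhos, anhydrous K3PO4, toluene, 80 °C) should give 1-[2-methoxy-4,6-bis(tert-butyldimethylsilyloxy)phenyl]-2-{2-(tert-butyldimethylsilyloxy)-3-[(2E)-3,7-dimethylocta-2,6-dienyl]-4-methoxyphenyl}ethanone F4. Its doubly activated methylene undergoes direct Regitz diazo transfer (p-ABSA, DBU, dry MeCN, 0 °C) to 15.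

Step 3. What may go wrong is competing deprotonation of the benzylic-allylic CH2 or partial lithiation ortho to the methoxy group. The fallback reverses the order, so that no strong base meets the geranyl chain. It sets out from phenol 1 and bromide 3 and comes back to the route at 8, which also makes steps 1, 2 and 4 unnecessary. Iodination of 1 under weakly basic conditions (I2, NaHCO3, THF/H2O, 0 °C) goes ortho to the OH at the less hindered site and para to OMe, and should give 2-iodo-5-methoxyphenol F5. Its sodium phenoxide in a non-polar medium (NaH, toluene, 0 °C; then 3, 23 °C) undergoes ortho C-allylation at the only free ortho position. The O-geranyl ether is the separable side product.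

Further compounds
F1 | step 9 | 5,7-bis(tert-butyldimethylsilyloxy)chroman-4-one | O=C1CCOc2cc(O[Si](C)(C)C(C)(C)C)cc(O[Si](C)(C)C(C)(C)C)c12
F2 | step 9 | racemic 5,7-bis(tert-butyldimethylsilyloxy)-3-{2-(tert-butyldimethylsilyloxy)-3-[(2E)-3,7-dimethylocta-2,6-dienyl]-4-methoxyphenyl}chroman-4-one | COc1ccc(C2COc3cc(O[Si](C)(C)C(C)(C)C)cc(O[Si](C)(C)C(C)(C)C)c3C2=O)c(O[Si](C)(C)C(C)(C)C)c1C/C=C(\C)CCC=C(C)C
F3 | step 9 | (3S,4S)-5,7-bis(tert-butyldimethylsilyloxy)-3-{2-(tert-butyldimethylsilyloxy)-3-[(2E)-3,7-dimethylocta-2,6-dienyl]-4-methoxyphenyl}chroman-4-ol (cis) | COc1ccc([C@H]2COc3cc(O[Si](C)(C)C(C)(C)C)cc(O[Si](C)(C)C(C)(C)C)c3[C@H]2O)c(O[Si](C)(C)C(C)(C)C)c1C/C=C(\C)CCC=C(C)C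
F4 | step 8 | 1-[2-methoxy-4,6-bis(tert-butyldimethylsilyloxy)phenyl]-2-{2-(tert-butyldimethylsilyloxy)-3-[(2E)-3,7-dimethylocta-2,6-dienyl]-4-methoxyphenyl}ethanone | COc1cc(O[Si](C)(C)C(C)(C)C)cc(O[Si](C)(C)C(C)(C)C)c1C(=O)Cc1ccc(OC)c(C/C=C(\C)CCC=C(C)C)c1O[Si](C)(C)C(C)(C)C
F5 | step 3 | 2-iodo-5-methoxyphenol | COc1ccc(I)c(O)c1
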